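**Plan**
Cuts, in retrosynthetic order: the ester C–O bond at C-6 (alcohol 15 + acid 16); C-4=CH2 (Wittig on a C-4 ketone); C-1–C-10 of ring A (radical closure); C-4–C-5 (vinyllithium + cyclobutanone). Ring B is the ring of (−)-menthone.
Enabling feature: C-10 is joined through C-5 to C-4, and C-4 through C-3 and C-2 to C-1. A C-4 ketone therefore makes C-5=C-10 of ring B an enone with C-10 as its β-carbon, and C-1 to C-4 can come in as one cyclobutanol ring whose C-4–C-1 bond, once cleaved, delivers that ketone and a C-1 radical together.
Forward: menthone 1 → enone 3 → iodo enone 4 → cis allylic silyl ether 6 → cyclobutanol 9 → ring A by ring expansion (11) → methylenation (12) → correction of C-6 (13 → 14 → 15) → esterification and deacetylation (19). Ring B is present from the start; ring A arises in step 6.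
Stereochemistry: C-7 from (−)-menthone; a temporary C-6 centre (silyloxy cis to isopropyl) from bulky-hydride reduction, which should steer C-10 and C-5 in the key step; the final C-6 centre from thermodynamic dissolving-metal reduction; the E-alkene comes with the acid.

Key step: step 6

Remark: atoms carry eudesmane numbers throughout (C-1 to C-3 ring A methylenes, C-4 methylidene carbon, C-5 ring-fusion CH, C-6 oxygen-bearing carbon, C-7 isopropyl-bearing carbon, C-10 methyl-bearing quaternary carbon); β is the face of ring B on which the isopropyl group lies, α the other face; (−)-menthone, cyclobutanone and (E)-4-acetoxycinnamic acid are taken as catalogue compounds.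

Step 1
Reactants: 1 (2S,5R)-5-methyl-2-(propan-2-yl)cyclohexan-1-one [(−)-menthone]
Product: 3 (6S)-3-methyl-6-(propan-2-yl)cyclohex-2-en-1-one [(S)-piperitone], via silyl enol ether 2 (not isolated)
Conditions: LiN(i-Pr)2, THF, −78 °C; Me3SiCl; solvent exchange; Pd(OAc)2 (10 mol %), O2 (1 atm), DMSO, rt
Reagents that add atoms: none
Why: Kinetic deprotonation should take the proton on the CH2 side of the ketone, away from the isopropyl-bearing stereocentre, and Saegusa–Ito oxidation of the silyl enol ether (C-palladation, then β-hydride elimination from the methyl-bearing carbon) should give the enone under neutral conditions that leave C-7 untouched.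

Step 2
Reactants: 3 (6S)-3-methyl-6-(propan-2-yl)cyclohex-2-en-1-one
Product: 4 (6S)-2-iodo-3-methyl-6-(propan-2-yl)cyclohex-2-en-1-one
Conditions: I2, pyridine/CH2Cl2 (1:1), DMAP (20 mol %), rt, dark
Reagents that add atoms: iodine [I][I]
Why: α-Iodination of an enone by the amine–iodine addition–elimination sequence (conjugate addition of the amine, iodination of the enolate, elimination) should place the halogen on C-5 for the later metalation, and the weak amine base should not enolise C-7.

Step 3
Reactants: 4 (6S)-2-iodo-3-methyl-6-(propan-2-yl)cyclohex-2-en-1-one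
Product: 5 (1R,6S)-2-iodo-3-methyl-6-(propan-2-yl)cyclohex-2-en-1-ol (hydroxyl β and cis to isopropyl)
Conditions: LiBH(s-Bu)3, THF, −78 °C; H2O
Reagents that add atoms: none
Why: In this 1,2-reduction of an α-iodo enone with a bulky trialkylborohydride the β,β-disubstituted iodoalkene should resist conjugate reduction and hydride should enter along the equatorial direction, as with 2-alkylcyclohexanones, so that the new C-6 hydroxyl group is pseudoaxial and cis to the isopropyl group (substrate control by C-7).

Step 4
Reactants: 5 (1R,6S)-2-iodo-3-methyl-6-(propan-2-yl)cyclohex-2-en-1-ol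
Product: 6 tert-butyl{[(1R,6S)-2-iodo-3-methyl-6-(propan-2-yl)cyclohex-2-en-1-yl]oxy}dimethylsilane
Conditions: t-BuMe2SiOTf, 2,6-lutidine, CH2Cl2, −78 → 0 °C
Reagents that add atoms: tert-butyldimethylsilyl trifluoromethanesulfonate CC(C)(C)[Si](C)(C)OS(=O)(=O)C(F)(F)F
Why: Silylation of a hindered secondary allylic alcohol with a silyl triflate and a hindered base installs the bulky group that is meant to shield the β face of the alkene in step 6.

Step 5
Reactants: 6 tert-butyl{[(1R,6S)-2-iodo-3-methyl-6-(propan-2-yl)cyclohex-2-en-1-yl]oxy}dimethylsilane; 7 cyclobutanone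
Product: 9 1-{(5S,6R)-6-[(tert-butyldimethylsilyl)oxy]-2-methyl-5-(propan-2-yl)cyclohex-1-en-1-yl}cyclobutan-1-ol, via vinyllithium 8 (not isolated)
Conditions: t-BuLi (2.1 equiv), Et2O, −78 °C; then 7, −78 → −20 °C; H2O
Reagents that add atoms: none
Why: Iodine–lithium exchange should give the vinyllithium, in which β-elimination of the silyloxy group is not possible because it would give a six-membered cyclic allene, and this should add 1,2 to the strained and highly electrophilic carbonyl group of cyclobutanone to form the C-4–C-5 bond.

Step 6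
Reactants: 9 1-{(5S,6R)-6-[(tert-butyldimethylsilyl)oxy]-2-methyl-5-(propan-2-yl)cyclohex-1-en-1-yl}cyclobutan-1-ol
Product: 11 (4aR,7S,8R,8aS)-8-[(tert-butyldimethylsilyl)oxy]-4a-methyl-7-(propan-2-yl)octahydronaphthalen-1(2H)-one, via ring-opened keto radical 10 (not isolated)
Conditions: [Ir(dF(CF3)ppy)2(5,5′-d(CF3)bpy)]PF6 (2 mol %), 2,4,6-collidine, 2,4,6-triisopropylbenzenethiol (5 mol %), CH2Cl2 (0.02 M), blue LEDs, rt
Reagents that add atoms: none
Why: Proton-coupled electron transfer from the tertiary O–H bond to the photoexcited iridium complex and collidine should give the cyclobutyloxy radical, strain-driven β-scission of its C-4–C-1 bond unveils the C-4 ketone and the primary C-1 radical 10, this radical adds to C-10 (now the β-carbon of the enone C-4=O/C-5=C-10), and the C-5 α-keto radical is quenched by hydrogen-atom transfer from the thiol, which the reduced photocatalyst and collidinium regenerate. The closest known reaction type is the photocatalytic alkoxy-radical ring expansion of 1-alkenylcycloalkanols to ring-enlarged ketones (cyclobutanol to cyclohexanone, the radical counterpart of the oxidative ring expansion of 1-arylcyclobutanols to 1-tetralones). Ring A closes in the 6-endo-trig mode, expected over 5-exo closure at C-5 because a nucleophilic alkyl radical bonds to the β-carbon of an enone and gives a tertiary α-keto radical, whereas C-5 is the electron-rich, doubly flanked α-carbon and the carbonyl group within the chain disfavours the five-membered transition state. The C-10 stereocentre is controlled by the C-6 silyloxy group, which allylic 1,2-strain with the C-5 acyl group should hold pseudoaxial on the β face (isopropyl pseudoequatorial), so that C-1 bonds to C-10 from the α face and the methyl group ends β, cis to the isopropyl group. The C-5 stereocentre is controlled in the hydrogen-atom transfer, which should arrive on the α face because the β face of the planar radical is covered by the new angular methyl group and the axial silyloxy group, giving the trans ring fusion. The step needs chemoselective O–H activation, 6-endo regioselectivity, cyclisation faster than reduction of radical 10 and facial control, which the single free hydroxyl group, the polarity match, high dilution with a low thiol loading and the pseudoaxial silyl ether are meant to secure in that order.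

Step 7
Reactants: 11 (4aR,7S,8R,8aS)-8-[(tert-butyldimethylsilyl)oxy]-4a-methyl-7-(propan-2-yl)octahydronaphthalen-1(2H)-one
Product: 12 tert-butyl{[(1R,2S,4aR,8aS)-4a-methyl-8-methylidene-2-(propan-2-yl)decahydronaphthalen-1-yl]oxy}dimethylsilane
Conditions: Ph3PCH3Br (3.0 equiv), KOt-Bu (2.8 equiv), THF, 0 → 40 °C
Reagents that add atoms: methyltriphenylphosphonium bromide C[P+](c1ccccc1)(c1ccccc1)c1ccccc1.[Br-]
Why: Wittig methylenation of the C-4 ketone is the classical way to the 4(15)-alkene of eudesmanes and is run with a slight deficit of base so that no free alkoxide is present to epimerise C-5 or eliminate the β-silyloxy group.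

Step 8
Reactants: 12 tert-butyl{[(1R,2S,4aR,8aS)-4a-methyl-8-methylidene-2-(propan-2-yl)decahydronaphthalen-1-yl]oxy}dimethylsilane
Product: 13 (1R,2S,4aR,8aS)-4a-methyl-8-methylidene-2-(propan-2-yl)decahydronaphthalen-1-ol (eudesm-4(15)-en-6β-ol)
Conditions: Bu4NF, THF, 50 °C
Reagents that add atoms: none
Why: Fluoride should cleave the Si–O bond of the hindered axial silyl ether and leave the alkene and all stereocentres untouched.

Step 9
Reactants: 13 (1R,2S,4aR,8aS)-4a-methyl-8-methylidene-2-(propan-2-yl)decahydronaphthalen-1-ol
Product: 14 (2S,4aR,8aS)-4a-methyl-8-methylidene-2-(propan-2-yl)octahydronaphthalen-1(2H)-one (eudesm-4(15)-en-6-one)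
Conditions: Dess–Martin periodinane, NaHCO3, CH2Cl2, 0 °C → rt; crude product used at once
Reagents that add atoms: none
Why: Dess–Martin oxidation under buffered and non-enolising conditions removes the temporary C-6 stereocentre and should give the β,γ-unsaturated ketone without moving the exocyclic double bond into conjugation, provided the product is not stored or exposed to acid or base.

Step 10
Reactants: 14 (2S,4aR,8aS)-4a-methyl-8-methylidene-2-(propan-2-yl)octahydronaphthalen-1(2H)-one
Product: 15 (1S,2S,4aR,8aS)-4a-methyl-8-methylidene-2-(propan-2-yl)decahydronaphthalen-1-ol (eudesm-4(15)-en-6α-ol)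
Conditions: Li, NH3 (l)/THF, t-BuOH, −78 °C (ketone added to the blue solution); then NH4Cl
Reagents that add atoms: none
Why: Dissolving-metal reduction of a cyclic ketone should give the thermodynamically preferred equatorial alcohol because the intermediate carbanion settles with oxygen equatorial before it is protonated on carbon, which here means the 6α alcohol trans to the isopropyl group (hydride reagents would be expected to return the axial 6β alcohol since the angular methyl group blocks axial attack), while electron transfer to the ketone should outrun enolisation and the isolated alkene is not reduced.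

Step 11
Reactants: 15 (1S,2S,4aR,8aS)-4a-methyl-8-methylidene-2-(propan-2-yl)decahydronaphthalen-1-ol; 16 (2E)-3-[4-(acetyloxy)phenyl]prop-2-enoic acid
Product: 18 (1S,2S,4aR,8aS)-4a-methyl-8-methylidene-2-(propan-2-yl)decahydronaphthalen-1-yl (2E)-3-[4-(acetyloxy)phenyl]prop-2-enoate, via mixed anhydride 17 (not isolated)
Conditions: 2,4,6-Cl3C6H2COCl, Et3N, THF, rt; then 15, DMAP, toluene, rt → 40 °C
Reagents that add atoms: none
Why: In this Yamaguchi esterification DMAP should attack the mixed anhydride at the less hindered cinnamoyl carbonyl and the resulting acylpyridinium should acylate the hindered equatorial alcohol with retention at C-6, the phenol being masked as its acetate.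

Step 12
Reactants: 18 (1S,2S,4aR,8aS)-4a-methyl-8-methylidene-2-(propan-2-yl)decahydronaphthalen-1-yl (2E)-3-[4-(acetyloxy)phenyl]prop-2-enoate
Product: 19 (1S,2S,4aR,8aS)-4a-methyl-8-methylidene-2-(propan-2-yl)decahydronaphthalen-1-yl (2E)-3-(4-hydroxyphenyl)prop-2-enoate
Conditions: pyrrolidine, CH2Cl2, rt
Reagents that add atoms: none
Why: Aminolysis of the aryl acetate by pyrrolidine should be far faster than attack on the hindered secondary cinnamate, so the phenol is freed selectively and the E-alkene and the ester are kept.

**Compound list**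
1 | (2S,5R)-5-methyl-2-(propan-2-yl)cyclohexan-1-one, (−)-menthone | CC(C)[C@@H]1CC[C@@H](C)CC1=O | starting material
2 | trimethyl{[(3R,6S)-3-methyl-6-(propan-2-yl)cyclohex-1-en-1-yl]oxy}silane | CC(C)[C@@H]1CC[C@@H](C)C=C1O[Si](C)(C)C | intermediate
3 | (6S)-3-methyl-6-(propan-2-yl)cyclohex-2-en-1-one, (S)-piperitone | CC1=CC(=O)[C@H](C(C)C)CC1 | intermediate
4 | (6S)-2-iodo-3-methyl-6-(propan-2-yl)cyclohex-2-en-1-one | CC1=C(I)C(=O)[C@H](C(C)C)CC1 | intermediate
5 | (1R,6S)-2-iodo-3-methyl-6-(propan-2-yl)cyclohex-2-en-1-ol (hydroxyl cis to isopropyl) | CC1=C(I)[C@H](O)[C@H](C(C)C)CC1 | intermediate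
6 | tert-butyl{[(1R,6S)-2-iodo-3-methyl-6-(propan-2-yl)cyclohex-2-en-1-yl]oxy}dimethylsilane | CC1=C(I)[C@H](O[Si](C)(C)C(C)(C)C)[C@H](C(C)C)CC1 | intermediate
7 | cyclobutanone | O=C1CCC1 | starting material
8 | {(5S,6R)-6-[(tert-butyldimethylsilyl)oxy]-2-methyl-5-(propan-2-yl)cyclohex-1-en-1-yl}lithium | CC1=C([Li])[C@H](O[Si](C)(C)C(C)(C)C)[C@H](C(C)C)CC1 | intermediate
9 | 1-{(5S,6R)-6-[(tert-butyldimethylsilyl)oxy]-2-methyl-5-(propan-2-yl)cyclohex-1-en-1-yl}cyclobutan-1-ol | CC1=C(C2(O)CCC2)[C@H](O[Si](C)(C)C(C)(C)C)[C@H](C(C)C)CC1 | intermediate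
10 | 4-{(5S,6R)-6-[(tert-butyldimethylsilyl)oxy]-2-methyl-5-(propan-2-yl)cyclohex-1-en-1-yl}-4-oxobutyl radical | CC1=C(C(=O)CC[CH2])[C@H](O[Si](C)(C)C(C)(C)C)[C@H](C(C)C)CC1 | intermediate
11 | (4aR,7S,8R,8aS)-8-[(tert-butyldimethylsilyl)oxy]-4a-methyl-7-(propan-2-yl)octahydronaphthalen-1(2H)-one (trans-fused, silyloxy axial and β) | O=C1CCC[C@]2(C)CC[C@@H](C(C)C)[C@@H](O[Si](C)(C)C(C)(C)C)[C@@H]12 | intermediate
12 | tert-butyl{[(1R,2S,4aR,8aS)-4a-methyl-8-methylidene-2-(propan-2-yl)decahydronaphthalen-1-yl]oxy}dimethylsilane | C=C1CCC[C@]2(C)CC[C@@H](C(C)C)[C@@H](O[Si](C)(C)C(C)(C)C)[C@@H]12 | intermediate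
13 | (1R,2S,4aR,8aS)-4a-methyl-8-methylidene-2-(propan-2-yl)decahydronaphthalen-1-ol, eudesm-4(15)-en-6β-ol | C=C1CCC[C@]2(C)CC[C@@H](C(C)C)[C@@H](O)[C@@H]12 | intermediate
14 | (2S,4aR,8aS)-4a-methyl-8-methylidene-2-(propan-2-yl)octahydronaphthalen-1(2H)-one, eudesm-4(15)-en-6-one | C=C1CCC[C@]2(C)CC[C@@H](C(C)C)C(=O)[C@@H]12 | intermediate
15 | (1S,2S,4aR,8aS)-4a-methyl-8-methylidene-2-(propan-2-yl)decahydronaphthalen-1-ol, eudesm-4(15)-en-6α-ol | C=C1CCC[C@]2(C)CC[C@@H](C(C)C)[C@H](O)[C@@H]12 | intermediate
16 | (2E)-3-[4-(acetyloxy)phenyl]prop-2-enoic acid | CC(=O)Oc1ccc(/C=C/C(=O)O)cc1 | starting material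
17 | (2E)-3-[4-(acetyloxy)phenyl]prop-2-enoic 2,4,6-trichlorobenzoic anhydride | CC(=O)Oc1ccc(/C=C/C(=O)OC(=O)c2c(Cl)cc(Cl)cc2Cl)cc1 | intermediate
18 | (1S,2S,4aR,8aS)-4a-methyl-8-methylidene-2-(propan-2-yl)decahydronaphthalen-1-yl (2E)-3-[4-(acetyloxy)phenyl]prop-2-enoate | C=C1CCC[C@]2(C)CC[C@@H](C(C)C)[C@H](OC(=O)/C=C/c3ccc(OC(C)=O)cc3)[C@@H]12 | intermediate
19 | (1S,2S,4aR,8aS)-4a-methyl-8-methylidene-2-(propan-2-yl)decahydronaphthalen-1-yl (2E)-3-(4-hydroxyphenyl)prop-2-enoate | C=C1CCC[C@]2(C)CC[C@@H](C(C)C)[C@H](OC(=O)/C=C/c3ccc(O)cc3)[C@@H]12 | target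

Total step count: 12. Longest linear sequence: 12 steps (1 to 19); 7 and 16 enter as single building blocks.

**Steps most likely to fail**

Step 6. What may go wrong: hydrogen-atom transfer to the ring-opened primary radical before it closes onto the tetrasubstituted C-5=C-10 bond, unproductive back electron transfer at the O–H activation stage, or closure on the wrong face of C-10. Fallback (sets out from 6, comes back at 11): vinyllithium 8 is made as in step 5 and acylated with 4-chloro-N-methoxy-N-methylbutanamide to give the chloro ketone F1. NaI in acetone then exchanges chloride for iodide to give the iodo ketone F2. Slow syringe-pump addition of Bu3SnH with AIBN in refluxing benzene would make the same C-1 radical by iodine abstraction, at a hydrogen-donor concentration low enough for the 6-endo closure to win, and should give 11.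

Step 10. What may go wrong: deprotonation at C-5 by amide or alkoxide, with migration of the exocyclic double bond into conjugation before electron transfer, or incomplete settling of the carbanion before protonation. Fallback (sets out from 13, comes back at 15): the C-6 centre is inverted by substitution instead of by oxidation and reduction. Mitsunobu reaction of 13 with 4-nitrobenzoic acid, PPh3 and diisopropyl azodicarboxylate would give the inverted 6α 4-nitrobenzoate F3, which K2CO3 in methanol would cleave to 15; ketone 14 is then never made.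

Step 7. What may go wrong: enolisation of the hindered ketone toward C-5 in place of ylide addition, followed by epimerisation of the ring fusion or β-elimination of silanolate. Fallback (sets out from 11, comes back at 12): Peterson olefination in two stages. Addition of the weakly basic organocerium reagent from Me3SiCH2Li and CeCl3 would give the β-hydroxysilane F4, and KH in THF would then bring about syn-elimination to 12.

Further compounds
F1 | step 6 | 4-chloro-1-{(5S,6R)-6-[(tert-butyldimethylsilyl)oxy]-2-methyl-5-(propan-2-yl)cyclohex-1-en-1-yl}butan-1-one | CC1=C(C(=O)CCCCl)[C@H](O[Si](C)(C)C(C)(C)C)[C@H](C(C)C)CC1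
F2 | step 6 | 4-iodo-1-{(5S,6R)-6-[(tert-butyldimethylsilyl)oxy]-2-methyl-5-(propan-2-yl)cyclohex-1-en-1-yl}butan-1-one | CC1=C(C(=O)CCCI)[C@H](O[Si](C)(C)C(C)(C)C)[C@H](C(C)C)CC1
F3 | step 10 | (1S,2S,4aR,8aS)-4a-methyl-8-methylidene-2-(propan-2-yl)decahydronaphthalen-1-yl 4-nitrobenzoate | C=C1CCC[C@]2(C)CC[C@@H](C(C)C)[C@H](OC(=O)c3ccc(cc3)[N+](=O)[O-])[C@@H]12
F4 | step 7 | (4aR,7S,8R,8aS)-8-[(tert-butyldimethylsilyl)oxy]-4a-methyl-7-(propan-2-yl)-1-[(trimethylsilyl)methyl]decahydronaphthalen-1-ol (carbinol configuration not defined) | C[Si](C)(C)CC1(O)CCC[C@]2(C)CC[C@@H](C(C)C)[C@@H](O[Si](C)(C)C(C)(C)C)[C@@H]12
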